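Numbering: enone half C1–C10 (ring A = C1–C5 + C10, ring B = C5–C10), saturated half C1′–C10′, linker C11 (on C9) and C12 (on C9′). Remark on the chemistry: the enone half is read as cis-fused (3-OH, H-5 and the C10 methyl on one face), the other half as a trans-decalin with equatorial 8′-methyl.
Retrosynthesis: C7=O is taken back to a silyl ether and C6 is lent a tert-butyl ester. Ring B is then a cyclohexene whose only π bond (C8=C9) lies opposite the C5–C6 edge, and C10 and C5 are tied by the four-atom chain C1–C4 of ring A, so C5–C10 and C6–C7 are cut together (intramolecular Diels–Alder reaction of a 1-silyloxy triene).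
Further cuts: C10–C1 (sp2–sp3 coupling of a Z-enol triflate), C9–C11 (alkylation of pentane-2,4-dione, which supplies C8, C9, C10 and both methyl groups) and C7–C8 (one-carbon homologation).
Forward: (R)-pantolactone → tether with dienophile 6; (+)-sclareolide → aldehyde 13 → diketone 16 → triflate 17 → enone 19 → triene 22 → rings A and B closed together → ketone unmasked, ester and silyl groups removed.
Stereochemistry: C3 is bought (pantolactone) and relayed to C5 and C10 in the cycloaddition; C5′, C9′ and C10′ come from sclareolide, C3′ from an enzymatic hydroxylation, C8′ from a thermodynamically controlled hydrogenation.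

Key step: step 16

Abbreviation: D = the saturated half attached through C9′: 3′β-(tert-butyldimethylsilyloxy)-4′,4′,8′α,10′β-tetramethyl-trans-decalin-9′β-yl (5′α-H, 8′β-H, 9′α-H). D(OH) is the same group with free 3′β-OH.

Step 1
Reactants: 1 (R)-pantolactone
Product: 2 (3R)-4,4-dimethyl-3-(triisopropylsilyloxy)oxolan-2-one
Conditions: i-Pr3SiOTf, 2,6-lutidine, CH2Cl2, 0 °C to rt
Reagents that add atoms: triisopropylsilyl trifluoromethanesulfonate (CC(C)[Si](OS(=O)(=O)C(F)(F)F)(C(C)C)C(C)C)
Why: O-silylation with a silyl triflate; the bulky triisopropylsilyl group is chosen because it should not migrate to the neopentyl alkoxide set free in step 3, and the stereocentre is not touched.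

Step 2
Reactants: 2 (3R)-4,4-dimethyl-3-(triisopropylsilyloxy)oxolan-2-one
Product: 3 (3R)-4,4-dimethyl-3-(triisopropylsilyloxy)oxolan-2-ol (lactol, both anomers)
Conditions: i-Bu2AlH, CH2Cl2, −78 °C
Reagents that add atoms: none
Why: Partial reduction of a lactone to the lactol, since the tetrahedral aluminium hemiacetal should be stable at low temperature; C3 is not epimerised.

Step 3
Reactants: 3 lactol
Product: 4 (3S)-2,2-dimethyl-3-(triisopropylsilyloxy)pent-4-en-1-ol
Conditions: Ph3PCH3Br, KOt-Bu, THF, 0 °C to rt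
Reagents that add atoms: methyltriphenylphosphonium bromide (C[P+](c1ccccc1)(c1ccccc1)c1ccccc1.[Br-])
Why: Wittig methylenation of the open hydroxy-aldehyde form of the lactol, a standard way to a terminal alkene that leaves the hindered α-silyloxy stereocentre intact.

Step 4
Reactants: 4 (3S)-2,2-dimethyl-3-(triisopropylsilyloxy)pent-4-en-1-ol
Product: 6 tert-butyl (2E,5S)-4,4-dimethyl-5-(triisopropylsilyloxy)hepta-2,6-dienoate, via aldehyde 5 (not isolated)
Conditions: Dess–Martin periodinane, CH2Cl2, rt; then Ph3P=CHCO2t-Bu, 40 °C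
Reagents that add atoms: tert-butyl (triphenylphosphoranylidene)acetate (CC(C)(C)OC(=O)C=P(c1ccccc1)(c1ccccc1)c1ccccc1)
Why: One-pot Dess–Martin oxidation and Wittig olefination with a stabilised ylide, which should give the E-enoate; the aldehyde has a quaternary α-carbon and cannot enolise.

Step 5
Reactants: 7 (+)-sclareolide
Product: 8 3β-hydroxysclareolide (3′S carbinol)
Conditions: cytochrome P450 BM3 (CYP102A1) variant in E. coli lysate, NADP+ (cat.), NADP-dependent alcohol dehydrogenase, i-PrOH, air, KH2PO4/K2HPO4 buffer pH 8, 25 °C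
Reagents that add atoms: dioxygen (O=O)
Why: Enzymatic C–H hydroxylation by a cytochrome P450 monooxygenase (hydrogen abstraction and oxygen rebound with retention), in which the engineered pocket presents the equatorial C3′–H of ring A, so the 3β alcohol should form, as is known for this substrate.

Step 6
Reactants: 8 3β-hydroxysclareolide
Product: 9 3β-(tert-butyldimethylsilyloxy)sclareolide
Conditions: t-BuMe2SiOTf, 2,6-lutidine, CH2Cl2, 0 °C
Reagents that add atoms: tert-butyldimethylsilyl trifluoromethanesulfonate (CC(C)(C)[Si](C)(C)OS(=O)(=O)C(F)(F)F)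
Why: O-silylation with a silyl triflate, which should protect the hindered neopentyl secondary alcohol for the triflation of step 12.

Step 7
Reactants: 9 3β-(tert-butyldimethylsilyloxy)sclareolide
Product: 10 hydroxy Weinreb amide, N-methoxy-N-methyl-2-(8′α-hydroxy-8′β-methyl analogue of D)acetamide
Conditions: MeNH(OMe)·HCl, AlMe3, CH2Cl2, 0 °C to rt
Reagents that add atoms: N,O-dimethylhydroxylamine hydrochloride (CNOC.Cl)
Why: Aluminium-amide aminolysis of the lactone (Weinreb amide formation) cleaves the acyl C–O bond, so the C8′ carbinol configuration is kept.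

Step 8
Reactants: 10 hydroxy Weinreb amide
Product: 11 N-methoxy-N-methyl-2-(8′-methylidene analogue of D)acetamide (exocyclic alkene)
Conditions: SOCl2, pyridine, CH2Cl2, −78 °C
Reagents that add atoms: none
Why: Dehydration of the tertiary alcohol through its chlorosulfite (pyridine-assisted elimination) should give mainly the exocyclic alkene; the minor C7′=C8′ isomer converges in step 9 and C9′ is not touched.

Step 9
Reactants: 11 exocyclic alkene
Product: 12 N-methoxy-N-methyl-2-D-acetamide (8′α-methyl, 8′β-H)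
Conditions: Mn(dpm)3 (10 mol%), PhSiH3, t-BuOOH, i-PrOH, rt
Reagents that add atoms: none
Why: Hydrogen-atom-transfer hydrogenation (Mukaiyama type), in which the tertiary C8′ radical takes up the second hydrogen under product-like control, so the methyl should end equatorial (α), trans to the C9′ chain and clear of the axial C10′ methyl.

Step 10
Reactants: 12 saturated Weinreb amide
Product: 13 2-D-acetaldehyde
Conditions: i-Bu2AlH, THF, −78 °C
Reagents that add atoms: none
Why: Reduction of a Weinreb amide to the aldehyde, which should stop at the chelated tetrahedral intermediate until work-up.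

Step 11
Reactants: 13 2-D-acetaldehyde; 14 pentane-2,4-dione
Product: 16 3-(2-D-ethyl)pentane-2,4-dione, via alkylidene diketone 15 (not isolated)
Conditions: Hantzsch ester, L-proline (20 mol%), CH2Cl2, rt
Reagents that add atoms: none
Why: Organocatalytic reductive alkylation (Knoevenagel condensation, then conjugate transfer hydrogenation of the alkylidene diketone by the Hantzsch ester), which forms the C9–C11 bond without a new stereocentre.

Step 12
Reactants: 16 3-(2-D-ethyl)pentane-2,4-dione
Product: 17 (Z)-3-(2-D-ethyl)-4-(trifluoromethylsulfonyloxy)pent-3-en-2-one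
Conditions: Tf2O, saturated aqueous LiOH, toluene, 5 °C
Reagents that add atoms: trifluoromethanesulfonic anhydride (O=S(=O)(OS(=O)(=O)C(F)(F)F)C(F)(F)F)
Why: Stereoselective enol triflate formation from the lithium-chelated U-shaped enolate should place OTf cis to the remaining acetyl group (Z); the two acetyl groups are equivalent, so there is no regiochemical question.

Step 13
Reactants: 17 Z-enol triflate; 6 tert-butyl (2E,5S)-4,4-dimethyl-5-(triisopropylsilyloxy)hepta-2,6-dienoate
Product: 19 tert-butyl (2E,5S,8Z)-9-acetyl-11-D-4,4,8-trimethyl-5-(triisopropylsilyloxy)undeca-2,8-dienoate, via B-alkyl borane 18 (not isolated)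
Conditions: 6, 9-borabicyclo[3.3.1]nonane, THF, 0 °C to rt; then 17, Pd(dppf)Cl2 (5 mol%), AsPh3, aqueous K3PO4, DMF, rt
Reagents that add atoms: none
Why: Anti-Markovnikov hydroboration of the vinyl group (the conjugated ester reacts far more slowly) and B-alkyl Suzuki–Miyaura coupling, which proceeds with retention at the vinyl carbon, so C1 should end cis to the acetyl group on the C9=C10 bond.

Step 14
Reactants: 19 Z-enone
Product: 20 the 9-(2-methyloxiran-2-yl) analogue of 19 (epoxide of the acetyl carbonyl, both C8 epimers)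
Conditions: ICH2Cl, n-BuLi, THF, −78 °C to rt
Reagents that add atoms: chloroiodomethane (ClCI)
Why: Halomethyllithium epoxidation (addition of chloromethyllithium to the ketone, then ring closure of the chlorohydrin alkoxide), which should spare the hindered tert-butyl enoate at −78 °C; the new centre at C8 is lost in step 15.

Step 15
Reactants: 20 epoxide
Product: 22 tert-butyl (2E,5S,8Z)-9-[(1E)-1-(tert-butyldimethylsilyloxy)prop-1-en-2-yl]-11-D-4,4,8-trimethyl-5-(triisopropylsilyloxy)undeca-2,8-dienoate, via aldehyde 21 (not isolated)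
Conditions: BF3·OEt2 (10 mol%), CH2Cl2, −78 °C; then Et3N, t-BuMe2SiOTf, −78 to 0 °C
Reagents that add atoms: tert-butyldimethylsilyl trifluoromethanesulfonate (CC(C)(C)[Si](C)(C)OS(=O)(=O)C(F)(F)F)
Why: Meinwald rearrangement (1,2-hydride shift from C7 to the tertiary allylic C8) gives the β,γ-unsaturated aldehyde, whose only α-hydrogen is removed on soft enolisation, so the C9=C10 geometry should be kept and the silyloxy group should take the less hindered E position.

Step 16
Reactants: 22 (1E,3Z)-1-silyloxy triene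
Product: 23 cis-fused cycloadduct: tert-butyl ester at C6 and OSi(t-Bu)Me2 at C7 on the ring of the target, 3β-OSi(i-Pr)3, 5β-H, 10β-Me, C9 bearing CH2CH2-D
Conditions: toluene (0.01 M), 2,6-di-tert-butyl-4-methylphenol, Et3N (trace), 140 °C, sealed silylated tube
Reagents that add atoms: none
Why: Thermal normal-demand intramolecular Diels–Alder reaction: the HOMO of the electron-rich 1-silyloxy diene (C7=C8–C9=C10) and the LUMO of the tert-butyl enoate (C5=C6) combine in a concerted, asynchronous suprafacial [4+2] step in which the oxygen-bearing C7 meets the ester α-carbon C6 and the nucleophilic terminus C10 meets the β-carbon C5. The closest known reaction type is the thermal cyclisation of 1,3,9-decatrienoates and of tethered 1-silyloxydienes to octalins. Ring B closes as the new cyclohexene of the cycloaddition (C8=C9 is the π bond left over), and ring A closes at the same moment as a fused six-membered ring across the tether C1–C4, helped by the gem-dimethyl group at C4. Because the tether is cis to C8 on the C9=C10 bond (inside position), it can reach C5 only with the tether exo and the ester endo, which places H-5 on the face of the C10 methyl (cis fusion); the diene face is chosen by C3, whose OSi(i-Pr)3 group should stay equatorial on the chair-like tether because the axial position would clash with C6, and this gives the all-cis 3,5,10 array (C5 S, C10 S). The centres formed at C6 and C7 (shown as the endo-ester, outside-silyloxy isomer) do not matter, since C7 becomes the ketone and C6 a methylene group. The step needs cis fusion, one diene face and a rate above that of the [1,5]-hydrogen shift of the Z-diene; the Z geometry fixed in steps 12 and 13, the C3 stereocentre and the matched silyloxy/ester polarisation are meant to secure these.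

Step 17
Reactants: 23 cycloadduct
Product: 24 triol ester (3β-OH, 7-OH, 3′β-OH, tert-butyl ester at C6; side chain CH2CH2-D(OH))
Conditions: HF·pyridine, pyridine, THF, 0 to 40 °C
Reagents that add atoms: none
Why: Fluoride-mediated desilylation of all three silyl ethers under buffered acidic conditions, which the tert-butyl ester and the β-hydroxy ester unit should tolerate.

Step 18
Reactants: 24 triol ester
Product: 25 β-keto ester (C7 ketone conjugated with C8=C9, tert-butyl ester at C6)
Conditions: MnO2 (activated, excess), CH2Cl2, rt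
Reagents that add atoms: none
Why: Chemoselective allylic oxidation, since only the C7 carbinol is allylic and the two saturated secondary alcohols should not react with MnO2.

Step 19
Reactants: 25 β-keto ester
Product: 26 target compound
Conditions: p-TsOH·H2O (10 mol%), toluene, 80 °C
Reagents that add atoms: none
Why: Acid-catalysed loss of isobutene from the tert-butyl β-keto ester and decarboxylation of the β-keto acid, which leaves C6 as CH2; C5 is β to the ketone and is not epimerised.

Compound list
1 | (R)-pantolactone, (3R)-3-hydroxy-4,4-dimethyloxolan-2-one | CC1(C)COC(=O)[C@@H]1O | starting material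
2 | (3R)-4,4-dimethyl-3-(triisopropylsilyloxy)oxolan-2-one | CC1(C)COC(=O)[C@@H]1O[Si](C(C)C)(C(C)C)C(C)C | intermediate
3 | (3R)-4,4-dimethyl-3-(triisopropylsilyloxy)oxolan-2-ol, both anomers | CC1(C)COC(O)[C@@H]1O[Si](C(C)C)(C(C)C)C(C)C | intermediate
4 | (3S)-2,2-dimethyl-3-(triisopropylsilyloxy)pent-4-en-1-ol | C=C[C@H](O[Si](C(C)C)(C(C)C)C(C)C)C(C)(C)CO | intermediate
5 | (3S)-2,2-dimethyl-3-(triisopropylsilyloxy)pent-4-enal (not isolated) | C=C[C@H](O[Si](C(C)C)(C(C)C)C(C)C)C(C)(C)C=O | intermediate
6 | tert-butyl (2E,5S)-4,4-dimethyl-5-(triisopropylsilyloxy)hepta-2,6-dienoate | C=C[C@H](O[Si](C(C)C)(C(C)C)C(C)C)C(C)(C)/C=C/C(=O)OC(C)(C)C | intermediate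
7 | (+)-sclareolide | O=C1C[C@H]2[C@](C)(O1)CC[C@H]3C(C)(C)CCC[C@]23C | starting material
8 | 3β-hydroxysclareolide | O=C1C[C@H]2[C@](C)(O1)CC[C@H]3C(C)(C)[C@@H](O)CC[C@]23C | intermediate
9 | 3β-(tert-butyldimethylsilyloxy)sclareolide | O=C1C[C@H]2[C@](C)(O1)CC[C@H]3C(C)(C)[C@@H](O[Si](C)(C)C(C)(C)C)CC[C@]23C | intermediate
10 | hydroxy Weinreb amide (8′α-OH, 8′β-Me, 9′β-CH2CON(OMe)Me) | CON(C)C(=O)C[C@H]1[C@](C)(O)CC[C@H]2C(C)(C)[C@@H](O[Si](C)(C)C(C)(C)C)CC[C@]12C | intermediate
11 | 8′-methylidene Weinreb amide | CON(C)C(=O)C[C@H]1C(=C)CC[C@H]2C(C)(C)[C@@H](O[Si](C)(C)C(C)(C)C)CC[C@]12C | intermediate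
12 | N-methoxy-N-methyl-2-D-acetamide (8′α-Me, 8′β-H) | CON(C)C(=O)C[C@H]1[C@H](C)CC[C@H]2C(C)(C)[C@@H](O[Si](C)(C)C(C)(C)C)CC[C@]12C | intermediate
13 | 2-D-acetaldehyde | O=CC[C@H]1[C@H](C)CC[C@H]2C(C)(C)[C@@H](O[Si](C)(C)C(C)(C)C)CC[C@]12C | intermediate
14 | pentane-2,4-dione | CC(=O)CC(C)=O | starting material
15 | 3-(2-D-ethylidene)pentane-2,4-dione (not isolated) | CC(=O)C(=CC[C@H]1[C@H](C)CC[C@H]2C(C)(C)[C@@H](O[Si](C)(C)C(C)(C)C)CC[C@]12C)C(C)=O | intermediate
16 | 3-(2-D-ethyl)pentane-2,4-dione | CC(=O)C(CC[C@H]1[C@H](C)CC[C@H]2C(C)(C)[C@@H](O[Si](C)(C)C(C)(C)C)CC[C@]12C)C(C)=O | intermediate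
17 | (Z)-3-(2-D-ethyl)-4-(trifluoromethylsulfonyloxy)pent-3-en-2-one | CC(=O)/C(CC[C@H]1[C@H](C)CC[C@H]2C(C)(C)[C@@H](O[Si](C)(C)C(C)(C)C)CC[C@]12C)=C(/C)OS(=O)(=O)C(F)(F)F | intermediate
18 | B-alkyl-9-borabicyclo[3.3.1]nonane from 6 (not isolated) | B1(CC[C@H](O[Si](C(C)C)(C(C)C)C(C)C)C(C)(C)/C=C/C(=O)OC(C)(C)C)C2CCCC1CCC2 | intermediate
19 | tert-butyl (2E,5S,8Z)-9-acetyl-11-D-4,4,8-trimethyl-5-(triisopropylsilyloxy)undeca-2,8-dienoate | CC(=O)/C(CC[C@H]1[C@H](C)CC[C@H]2C(C)(C)[C@@H](O[Si](C)(C)C(C)(C)C)CC[C@]12C)=C(/C)CC[C@H](O[Si](C(C)C)(C(C)C)C(C)C)C(C)(C)/C=C/C(=O)OC(C)(C)C | intermediate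
20 | 9-(2-methyloxiran-2-yl) analogue of 19, both C8 epimers | CC1(CO1)/C(CC[C@H]1[C@H](C)CC[C@H]2C(C)(C)[C@@H](O[Si](C)(C)C(C)(C)C)CC[C@]12C)=C(/C)CC[C@H](O[Si](C(C)C)(C(C)C)C(C)C)C(C)(C)/C=C/C(=O)OC(C)(C)C | intermediate
21 | 9-(1-oxopropan-2-yl) analogue of 19, β,γ-unsaturated aldehyde (not isolated) | O=CC(C)/C(CC[C@H]1[C@H](C)CC[C@H]2C(C)(C)[C@@H](O[Si](C)(C)C(C)(C)C)CC[C@]12C)=C(/C)CC[C@H](O[Si](C(C)C)(C(C)C)C(C)C)C(C)(C)/C=C/C(=O)OC(C)(C)C | intermediate
22 | (1E,3Z)-1-silyloxy triene, 9-[(1E)-1-(tert-butyldimethylsilyloxy)prop-1-en-2-yl] analogue of 19 | CC(C)(C)[Si](C)(C)O/C=C(C)/C(CC[C@H]1[C@H](C)CC[C@H]2C(C)(C)[C@@H](O[Si](C)(C)C(C)(C)C)CC[C@]12C)=C(/C)CC[C@H](O[Si](C(C)C)(C(C)C)C(C)C)C(C)(C)/C=C/C(=O)OC(C)(C)C | intermediate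
23 | cis-fused cycloadduct (6-CO2t-Bu, 7-OSi(t-Bu)Me2, 3β-OSi(i-Pr)3, 5β-H, 10β-Me) | CC1=C(CC[C@H]2[C@H](C)CC[C@H]3C(C)(C)[C@@H](O[Si](C)(C)C(C)(C)C)CC[C@]23C)[C@@]2(C)CC[C@H](O[Si](C(C)C)(C(C)C)C(C)C)C(C)(C)[C@H]2[C@H](C(=O)OC(C)(C)C)[C@@H]1O[Si](C)(C)C(C)(C)C | intermediate
24 | triol ester (3β-OH, 7-OH, 3′β-OH, 6-CO2t-Bu) | CC1=C(CC[C@H]2[C@H](C)CC[C@H]3C(C)(C)[C@@H](O)CC[C@]23C)[C@@]2(C)CC[C@H](O)C(C)(C)[C@H]2[C@H](C(=O)OC(C)(C)C)[C@@H]1O | intermediate
25 | β-keto ester (7-oxo-8-ene, 6-CO2t-Bu, C6 epimers) | CC1=C(CC[C@H]2[C@H](C)CC[C@H]3C(C)(C)[C@@H](O)CC[C@]23C)[C@@]2(C)CC[C@H](O)C(C)(C)[C@H]2C(C(=O)OC(C)(C)C)C1=O | intermediate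
26 | CNP0290352.1 | CC1=C(CC[C@H]2[C@H](C)CC[C@H]3C(C)(C)[C@@H](O)CC[C@]23C)[C@@]2(C)CC[C@H](O)C(C)(C)[C@H]2CC1=O | target

Total step count: 19. Longest linear sequence: 15 steps (steps 5 to 19, from sclareolide 7).

Steps most likely to fail

Step 16. The cycloaddition may be outrun by the [1,5]-hydrogen shift of the Z-diene, or stall because the bond between the fully substituted C10 and the neopentyl C5 is very congested. The fallback closes both rings by an anionic sequence instead of a pericyclic one. It sets out from epoxide 20, which is rearranged as in step 15 but worked up cold at the aldehyde stage (21). Treatment of 21 with KN(SiMe3)2 in THF at −78 °C should give the dienolate, which adds through C10 to C5 of the enoate (intramolecular Michael addition, ring A); the ester enolate then closes onto the aldehyde carbon C7 (aldol addition, ring B). Addition of t-BuMe2SiOTf to the same flask gives 23, where the route is rejoined. The ring fusion would then rest on the cyclic chelated transition state and would have to be confirmed.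

Step 15. Opening of the epoxide may end in proton loss from the allyl cation, or the β,γ-unsaturated aldehyde may slip into conjugation, which would scramble the C9=C10 geometry. The fallback avoids any cationic stage. It sets out from ketone 19, which is converted by the boron-Wittig olefination with LiCH(Bpin)2 (from CH2(Bpin)2 and lithium 2,2,6,6-tetramethylpiperidide, THF, −78 °C to rt) into the (1E,3Z)-dienyl pinacol boronate F1. Thermal intramolecular Diels–Alder reaction of F1 (toluene, 150 °C) should give the allylic pinacol boronate cycloadduct F2, and oxidation with NaBO3·4H2O (THF/H2O, rt) should give the C7 allylic alcohol F3. F3 takes the place of 23 in step 17 and comes back to the route at 24.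

Step 9. Hydrogen may be delivered to the wrong face of C8′, which would leave the methyl axial.

Further compounds
F0 | step 16 | none | none
F1 | step 15 | (1E,3Z)-dienyl pinacol boronate, 9-[(1E)-1-(4,4,5,5-tetramethyl-1,3,2-dioxaborolan-2-yl)prop-1-en-2-yl] analogue of 19 | CC1(C)OB(OC1(C)C)/C=C(C)/C(CC[C@H]1[C@H](C)CC[C@H]2C(C)(C)[C@@H](O[Si](C)(C)C(C)(C)C)CC[C@]12C)=C(/C)CC[C@H](O[Si](C(C)C)(C(C)C)C(C)C)C(C)(C)/C=C/C(=O)OC(C)(C)C
F2 | step 15 | allylic pinacol boronate cycloadduct (Bpin at C7 in place of the silyloxy group of 23) | CC1=C(CC[C@H]2[C@H](C)CC[C@H]3C(C)(C)[C@@H](O[Si](C)(C)C(C)(C)C)CC[C@]23C)[C@@]2(C)CC[C@H](O[Si](C(C)C)(C(C)C)C(C)C)C(C)(C)[C@H]2[C@H](C(=O)OC(C)(C)C)[C@@H]1B1OC(C)(C)C(C)(C)O1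
F3 | step 15 | C7 allylic alcohol cycloadduct (3β-OSi(i-Pr)3, 3′β-OSi(t-Bu)Me2, 6-CO2t-Bu) | CC1=C(CC[C@H]2[C@H](C)CC[C@H]3C(C)(C)[C@@H](O[Si](C)(C)C(C)(C)C)CC[C@]23C)[C@@]2(C)CC[C@H](O[Si](C(C)C)(C(C)C)C(C)C)C(C)(C)[C@H]2[C@H](C(=O)OC(C)(C)C)[C@@H]1O
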